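**Assumption:** the target has no stereogenic element, so the compound as drawn is the only species required; intermediates that carry a stereocentre are racemic and the chalcone is the E isomer.

## Retrosynthetic overview

1. Target ⇐ 3,5,7,8,2'-pentamethoxyflavone, by chelation-controlled cleavage of the 5-OMe only (last step).
2. 3-OMe ⇐ flavonol ⇐ flavone, by C-3 oxygenation (DMDO epoxidation and acid rearrangement) followed by O-methylation.
3. Ring C (the pyranone) is the only ring built; it is closed by oxidative oxa-Michael cyclisation of a 2'-hydroxychalcone. Rings A and B come from purchased arenes.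
4. Key C–C bond (future C2–C3): Claisen–Schmidt aldol condensation of 2'-hydroxy-3',4',6'-trimethoxyacetophenone with 2-methoxybenzaldehyde.
5. The acetophenone ⇐ 1,2,3,5-tetramethoxybenzene (Friedel–Crafts acetylation with selective ortho-demethylation) ⇐ 3,4,5-trimethoxyphenol.

## Route

**Step 1**
Reactants: 1 3,4,5-trimethoxyphenol
Product: 2 1,2,3,5-tetramethoxybenzene
Conditions: MeI (1.5 equiv), K2CO3 (2 equiv), acetone, reflux, 12 h
Reagents that add atoms: iodomethane, CI
Why: Williamson O-methylation (SN2 of the phenoxide on MeI) of an unhindered, electron-rich phenol is essentially quantitative.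

**Step 2**
Reactants: 2 1,2,3,5-tetramethoxybenzene
Product: 5 2'-hydroxy-3',4',6'-trimethoxyacetophenone, via 2',3',4',6'-tetramethoxyacetophenone 3 (not isolated), via dichloroaluminium phenolate 4 (not isolated)
Conditions: AcCl (1.2 equiv), AlCl3 (2.5 equiv), Et2O, 0 °C → rt, 24 h; then ice-water
Reagents that add atoms: acetyl chloride, CC(=O)Cl
Why: Friedel–Crafts acylation can only occur at the two equivalent free ring positions, and AlCl3 chelated to the new carbonyl then cleaves the sterically compressed ortho-methoxy group flanked by the acetyl and the neighbouring OMe rather than the 6'-OMe, the resulting six-membered aluminium chelate stopping further ether cleavage.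

**Step 3**
Reactants: 5 2'-hydroxy-3',4',6'-trimethoxyacetophenone; 6 2-methoxybenzaldehyde
Product: 8 (E)-2'-hydroxy-2,3',4',6'-tetramethoxychalcone, via racemic aldol adduct 7 (not isolated)
Conditions: KOH (50% aq., 5 equiv), EtOH, 0 °C → rt, 48 h; then 2 M HCl, 0 °C
Reagents that add atoms: none
Why: intermolecular crossed aldol (Claisen–Schmidt) condensation of the methyl ketone enolate with a non-enolisable aldehyde forms the C–C bond, and E1cB dehydration of the aldol gives the thermodynamically favoured E-enone, leaving no stereocentre.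

**Step 4**
Reactants: 8 (E)-2'-hydroxy-2,3',4',6'-tetramethoxychalcone
Product: 10 5,7,8,2'-tetramethoxyflavone, via racemic flavanone 9 (not isolated)
Conditions: I2 (10 mol %), DMSO, 130 °C, 2 h
Reagents that add atoms: none
Why: oxidative cyclisation in which intramolecular oxa-Michael addition of the 2'-phenol gives the flavanone, which is dehydrogenated by α-iodination and HI elimination while DMSO re-oxidises HI to I2, so the C-2 stereocentre of 9 disappears.

**Step 5**
Reactants: 10 5,7,8,2'-tetramethoxyflavone
Product: 12 3-hydroxy-5,7,8,2'-tetramethoxyflavone, via racemic flavone 2,3-epoxide 11 (not isolated)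
Conditions: DMDO (0.08 M in acetone, 2.5 equiv), CH2Cl2, 0 °C → rt, 24 h, dark; evaporate; then p-TsOH·H2O (5 mol %), CH2Cl2, rt, 1 h
Reagents that add atoms: dimethyldioxirane, CC1(C)OO1
Why: electrophilic epoxidation of the enol-ether-like C2=C3 bond by neutral DMDO gives the 2,3-epoxide, which under acid catalysis opens at C-2 (oxocarbenium stabilised by O-1 and the aryl group) and loses H-3 to give the flavonol, removing both epoxide stereocentres.

**Step 6**
Reactants: 12 3-hydroxy-5,7,8,2'-tetramethoxyflavone
Product: 13 3,5,7,8,2'-pentamethoxyflavone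
Conditions: MeI (3 equiv), K2CO3 (3 equiv), DMF, 40 °C, 6 h
Reagents that add atoms: iodomethane, CI
Why: Williamson O-methylation of the only acidic group in the molecule, the enolic 3-OH.

**Step 7**
Reactants: 13 3,5,7,8,2'-pentamethoxyflavone
Product: 15 5-hydroxy-3,7,8,2'-tetramethoxyflavone, via 5-O-dichloroboryl chelate 14 (not isolated)
Conditions: BCl3 (1.0 M in CH2Cl2, 1.5 equiv), CH2Cl2, −78 °C → 0 °C, 2 h; then ice-water
Reagents that add atoms: none
Why: chelation-controlled Lewis-acid ether cleavage, in which BCl3 bridges the C-4 carbonyl and the peri 5-OMe in a six-membered chelate so chloride removes only that methyl group at low temperature, and hydrolysis releases the hydrogen-bonded 5-OH while the 3-, 7-, 8- and 2'-OMe groups remain.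

## Compound list

1 | 3,4,5-trimethoxyphenol | COc1cc(O)cc(OC)c1OC | starting material
2 | 1,2,3,5-tetramethoxybenzene | COc1cc(OC)c(OC)c(OC)c1 | intermediate
3 | 2',3',4',6'-tetramethoxyacetophenone, 1-(2,3,4,6-tetramethoxyphenyl)ethanone (formed in the flask) | CC(=O)c1c(OC)cc(OC)c(OC)c1OC | intermediate
4 | dichloroaluminium 2-acetyl-3,5,6-trimethoxyphenolate (chelated phenolate before work-up) | CC(=O)c1c(OC)cc(OC)c(OC)c1O[Al](Cl)Cl | intermediate
5 | 2'-hydroxy-3',4',6'-trimethoxyacetophenone, 1-(2-hydroxy-3,4,6-trimethoxyphenyl)ethanone | CC(=O)c1c(OC)cc(OC)c(OC)c1O | intermediate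
6 | 2-methoxybenzaldehyde | COc1ccccc1C=O | starting material
7 | 3-hydroxy-1-(2-hydroxy-3,4,6-trimethoxyphenyl)-3-(2-methoxyphenyl)propan-1-one (racemic aldol adduct, formed in the flask) | COc1ccccc1C(O)CC(=O)c1c(OC)cc(OC)c(OC)c1O | intermediate
8 | (E)-1-(2-hydroxy-3,4,6-trimethoxyphenyl)-3-(2-methoxyphenyl)prop-2-en-1-one | COc1ccccc1/C=C/C(=O)c1c(OC)cc(OC)c(OC)c1O | intermediate
9 | 5,7,8-trimethoxy-2-(2-methoxyphenyl)chroman-4-one (racemic flavanone, formed in the flask) | COc1ccccc1C1CC(=O)c2c(OC)cc(OC)c(OC)c2O1 | intermediate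
10 | 5,7,8-trimethoxy-2-(2-methoxyphenyl)-4H-chromen-4-one | COc1ccccc1-c1cc(=O)c2c(OC)cc(OC)c(OC)c2o1 | intermediate
11 | 2,3-epoxy-5,7,8-trimethoxy-2-(2-methoxyphenyl)chroman-4-one (racemic, oxirane fused across C2–C3, formed in the flask) | COc1ccccc1C12Oc3c(OC)c(OC)cc(OC)c3C(=O)C1O2 | intermediate
12 | 3-hydroxy-5,7,8-trimethoxy-2-(2-methoxyphenyl)-4H-chromen-4-one | COc1ccccc1-c1oc2c(OC)c(OC)cc(OC)c2c(=O)c1O | intermediate
13 | 3,5,7,8-tetramethoxy-2-(2-methoxyphenyl)-4H-chromen-4-one | COc1ccccc1-c1oc2c(OC)c(OC)cc(OC)c2c(=O)c1OC | intermediate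
14 | 5-(dichloroboryloxy)-3,7,8-trimethoxy-2-(2-methoxyphenyl)-4H-chromen-4-one (boron chelated to the C-4 carbonyl, before work-up) | COc1ccccc1-c1oc2c(OC)c(OC)cc(OB(Cl)Cl)c2c(=O)c1OC | intermediate
15 | 5-hydroxy-3,7,8-trimethoxy-2-(2-methoxyphenyl)-4H-chromen-4-one (5-hydroxy-3,7,8,2'-tetramethoxyflavone) | COc1ccccc1-c1oc2c(OC)c(OC)cc(O)c2c(=O)c1OC | target

## Summary

Total step count: 7.
Longest linear sequence: 7 steps (1 → 2 → 5 → 8 → 10 → 12 → 13 → 15); 2-methoxybenzaldehyde 6 enters in step 3.

## Steps most likely to fail, with fallbacks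

**Step 3 (the aldol condensation).** The ketone reacts as its phenoxide and its carbonyl is flanked by two ortho substituents, so the condensation may be slow or incomplete. The fallback sets out from 5 and comes back at 8. The phenol of 5 is masked with NaH and chloromethyl methyl ether in DMF at 0 °C to give 1-[2-(methoxymethoxy)-3,4,6-trimethoxyphenyl]ethanone F1, whose enolate forms without a competing phenoxide. Condensation of F1 with 6 (KOH, EtOH, rt) gives (E)-1-[2-(methoxymethoxy)-3,4,6-trimethoxyphenyl]-3-(2-methoxyphenyl)prop-2-en-1-one F2. HCl in MeOH at 45 °C removes the acetal and returns chalcone 8. Any flavanone 9 formed under the acid is harmless, because it is the intermediate of step 4.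

**Step 5 (C-3 oxygenation with DMDO).** The electron-rich ring A or the hindered C2=C3 bond next to the ortho-substituted ring B could give over-oxidation or low conversion. The fallback sets out from 10 and comes back at 12, replacing electrophilic oxygen transfer with a carbanion route. LiN(i-Pr)2 (1.2 equiv) in THF at −78 °C deprotonates C-3 to give 3-lithio-5,7,8-trimethoxy-2-(2-methoxyphenyl)-4H-chromen-4-one F3. This is trapped with B(OMe)3 to give dimethyl [5,7,8-trimethoxy-2-(2-methoxyphenyl)-4-oxo-4H-chromen-3-yl]boronate F4. Oxidation in the same flask with AcOH and 30% H2O2 (0 °C → rt; aryl migration from boron to oxygen, then hydrolysis) gives flavonol 12.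

**Step 7 (selective 5-O-demethylation).** The 3-OMe can also chelate to the carbonyl and might be cleaved competitively. The fallback sets out from 12 and comes back at 15, inverting the order so that no 3-OMe is present during ether cleavage. Flavonol 12 is treated with BCl3 (3 equiv, CH2Cl2, −78 °C → rt, then water) to give 3,5-dihydroxy-7,8-dimethoxy-2-(2-methoxyphenyl)-4H-chromen-4-one F5. Me2SO4 (1.05 equiv) with K2CO3 in refluxing acetone then methylates only the 3-OH, because the 5-OH is locked in a strong hydrogen bond to the carbonyl and is the least reactive hydroxyl of a flavonol; this gives 15 directly.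

## Further compounds

F1 | step 3 | 1-[2-(methoxymethoxy)-3,4,6-trimethoxyphenyl]ethanone | CC(=O)c1c(OC)cc(OC)c(OC)c1OCOC
F2 | step 3 | (E)-1-[2-(methoxymethoxy)-3,4,6-trimethoxyphenyl]-3-(2-methoxyphenyl)prop-2-en-1-one | COCOc1c(OC)c(OC)cc(OC)c1C(=O)/C=C/c1ccccc1OC
F3 | step 5 | 3-lithio-5,7,8-trimethoxy-2-(2-methoxyphenyl)-4H-chromen-4-one | [Li]c1c(-c2ccccc2OC)oc2c(OC)c(OC)cc(OC)c2c1=O
F4 | step 5 | dimethyl [5,7,8-trimethoxy-2-(2-methoxyphenyl)-4-oxo-4H-chromen-3-yl]boronate | COB(OC)c1c(-c2ccccc2OC)oc2c(OC)c(OC)cc(OC)c2c1=O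
F5 | step 7 | 3,5-dihydroxy-7,8-dimethoxy-2-(2-methoxyphenyl)-4H-chromen-4-one | COc1ccccc1-c1oc2c(OC)c(OC)cc(O)c2c(=O)c1O
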